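**Retrosynthetic overview**
- The target comes from hydrogenolysis of its 5,7-di-O-benzyl ether.
- The key disconnection is C2–C1′: a 2-unsubstituted 3-hydroxychromone (rings A/C complete) is joined to 2,3-dimethoxyphenol. The phenol is dearomatized to its o-quinone monoketal (polarity reversal of ring B), a Michael addition follows, and loss of methanol re-aromatizes ring B.
- Enabling feature: the C3–OH enol of the pyranone ring (O1–C2=C3(OH)–C4=O) makes C2–H a nucleophilic enol carbon. The O3′H/O4′Me catechol monoether of ring B can be oxidized to a 6,6-dimethoxycyclohexa-2,4-dienone in which C1′ (meta to O3′, para to C4′) is the electrophilic β-carbon, and whose ketone returns as the free 3′-OH.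
- The 3-hydroxychromone comes from the chromone (epoxidation/isomerization), the chromone from enaminone cyclization (O1–C2 bond) of a 2-hydroxy-3-methoxy-4,6-bis(benzyloxy)acetophenone, and that from ortho-iodination/copper methoxylation of 2,4-bis(benzyloxy)-6-hydroxyacetophenone.
- Ring order: ring A is bought, ring C is closed in step 3, ring B is bought as a phenol and attached in step 5.

Key step: step 5

Remark: the target is an achiral, planar flavonol without stereocentres, so no stereocontrol is needed; the transient stereocentres of 6 and 10 are racemic and are erased within the same step.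
Remark: compound 1 is taken as a catalogue compound (it is otherwise the dibenzylation product of 2,4,6-trihydroxyacetophenone).

**Step 1**
Reactants: 1 1-[2,4-bis(benzyloxy)-6-hydroxyphenyl]ethan-1-one
Product: 2 1-[4,6-bis(benzyloxy)-2-hydroxy-3-iodophenyl]ethan-1-one
Conditions: BnMe3N+ ICl2− (1.05 equiv), CaCO3, CH2Cl2/MeOH, rt
Reagents that add atoms: benzyltrimethylammonium dichloroiodate, C[N+](C)(C)Cc1ccccc1.Cl[I-]Cl
Why: Electrophilic aromatic iodination with a dichloroiodate is expected to go ortho to the free phenol OH, at the carbon between OH and OBn, as is usual for 2-hydroxy-4,6-dialkoxyacetophenones, and this carbon becomes C8.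

**Step 2**
Reactants: 2 1-[4,6-bis(benzyloxy)-2-hydroxy-3-iodophenyl]ethan-1-one
Product: 3 1-[4,6-bis(benzyloxy)-2-hydroxy-3-methoxyphenyl]ethan-1-one
Conditions: NaOMe (5 equiv), CuI (cat.), MeOH/DMF, 100 °C; acidic work-up
Reagents that add atoms: sodium methoxide, C[O-].[Na+]
Why: Ullmann-type copper-catalysed methoxylation of an o-halophenol (the reaction type that converts 5-halovanillins into syringaldehyde) should replace iodide by methoxide with help of the neighbouring phenoxide, while the benzyl ethers and the hindered methyl ketone tolerate methoxide.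

**Step 3**
Reactants: 3 1-[4,6-bis(benzyloxy)-2-hydroxy-3-methoxyphenyl]ethan-1-one
Product: 5 5,7-bis(benzyloxy)-8-methoxy-4H-chromen-4-one, via enaminone 4 (not isolated)
Conditions: Me2NCH(OMe)2 (3 equiv), toluene, 100 °C; then conc. HCl, CH2Cl2, rt
Reagents that add atoms: N,N-dimethylformamide dimethyl acetal, COC(OC)N(C)C
Why: Condensation of the methyl ketone with the amide acetal gives the enaminone, and acid-promoted 6-endo addition of the only free ortho OH to the β-carbon with loss of dimethylamine closes the pyranone ring (enaminone chromone synthesis), which fixes the methoxy group at C8 because the other ortho oxygen is benzylated.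

**Step 4**
Reactants: 5 5,7-bis(benzyloxy)-8-methoxy-4H-chromen-4-one
Product: 7 5,7-bis(benzyloxy)-3-hydroxy-8-methoxy-4H-chromen-4-one, via chromone 2,3-epoxide 6 (not isolated)
Conditions: 30% H2O2, aq. NaOH, CH2Cl2/MeOH, 0 °C; then TsOH·H2O (cat.), CH2Cl2, rt
Reagents that add atoms: hydrogen peroxide, OO
Why: Weitz–Scheffer nucleophilic epoxidation of the chromone C2=C3 bond, then acid-catalysed opening of the epoxide at the acetal-like C2 and loss of the C3 proton, is the usual way to 2-unsubstituted 3-hydroxychromones and leaves aryl ethers untouched.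

**Step 5**
Reactants: 7 5,7-bis(benzyloxy)-3-hydroxy-8-methoxy-4H-chromen-4-one; 8 2,3-dimethoxyphenol
Product: 11 5,7-bis(benzyloxy)-3-hydroxy-2-(3-hydroxy-4,5-dimethoxyphenyl)-8-methoxy-4H-chromen-4-one, via o-quinone monoketal 9 (not isolated), via Michael adduct 10 (not isolated)
Conditions: (i) 8 (1.5 equiv), PhI(OAc)2 (1.45 equiv), MeOH, 0 °C; (ii) 7 (1.0 equiv), Et3N, CH2Cl2/MeOH, 0 °C → rt; (iii) aq. HCl work-up, then TsOH·H2O (cat.), CH2Cl2/MeOH, rt if methanol loss is incomplete
Reagents that add atoms: methanol, CO (enters 9 and 10 as one of the two ketal methoxy groups; one of the two leaves again, so the 4′-OMe of 11 stems from 8 or from the solvent)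
Why: Proposed new method: oxidation of 8 by PhI(OAc)2 in methanol traps the phenoxenium ion at the methoxy-bearing ortho carbon and gives the o-quinone monoketal 9, in which the carbon meta to the former phenol oxygen and para to the ketal carbon is the β-carbon of a dienone, while Et3N turns 7 into a 3-oxido-4-pyranone whose only nucleophilic carbon is the enol carbon C2, so that a Michael addition joins two carbons that are both nucleophilic in the aromatic parents and gives 10. Loss of methanol from the ketal of 10 (enolization, then 1,4-elimination, finished by acid) restores the aromatic B ring and returns the dienone carbonyl as the free 3′-OH, so that no B-ring protecting group or metal handle is needed. The closest known reaction types are the Michael addition–aromatization of indoles and other soft carbon nucleophiles with masked o-benzoquinones and the amine-catalysed Michael additions of kojic acid and 3-hydroxychromones through the carbon next to the enolic OH. No ring is closed, and the one sp3 stereocentre of 10 is racemic and is erased on aromatization. The step needs 1,4- and not 1,6-addition or [4+2] cycloaddition at the dienone and C- and not O-attack of the oxido-pyranone: the δ-carbon of 9 carries a donating methoxy group and lies next to the quaternary ketal carbon, which leaves the unsubstituted β-carbon as the open site, and only the adduct at that carbon is drained irreversibly by aromatization, whereas O- and δ-adducts can revert. The benzyl ethers on O5 and O7 keep the A-ring oxygens silent, and the oxidant is used up by the excess of 8 before 7 is added.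

**Step 6**
Reactants: 11 5,7-bis(benzyloxy)-3-hydroxy-2-(3-hydroxy-4,5-dimethoxyphenyl)-8-methoxy-4H-chromen-4-one
Product: 12 3,5,7-trihydroxy-2-(3-hydroxy-4,5-dimethoxyphenyl)-8-methoxy-4H-chromen-4-one (CNP0225742.0)
Conditions: H2 (1 atm), 10% Pd/C, EtOAc/MeOH, rt
Reagents that add atoms: none
Why: Hydrogenolysis of the two aryl benzyl ethers on Pd/C under neutral conditions should spare the tetrasubstituted, conjugated C2=C3 bond of the flavonol and uses no acid that could trigger Wessely–Moser isomerization of the 5-hydroxy-8-methoxy A ring.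

**Compound list**
1 | 1-[2,4-bis(benzyloxy)-6-hydroxyphenyl]ethan-1-one | CC(=O)c1c(O)cc(OCc2ccccc2)cc1OCc1ccccc1 | starting material
2 | 1-[4,6-bis(benzyloxy)-2-hydroxy-3-iodophenyl]ethan-1-one | CC(=O)c1c(O)c(I)c(OCc2ccccc2)cc1OCc1ccccc1 | intermediate
3 | 1-[4,6-bis(benzyloxy)-2-hydroxy-3-methoxyphenyl]ethan-1-one | CC(=O)c1c(O)c(OC)c(OCc2ccccc2)cc1OCc1ccccc1 | intermediate
4 | (E)-1-[4,6-bis(benzyloxy)-2-hydroxy-3-methoxyphenyl]-3-(dimethylamino)prop-2-en-1-one | CN(C)/C=C/C(=O)c1c(O)c(OC)c(OCc2ccccc2)cc1OCc1ccccc1 | intermediate (not isolated)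
5 | 5,7-bis(benzyloxy)-8-methoxy-4H-chromen-4-one | O=c1ccoc2c(OC)c(OCc3ccccc3)cc(OCc3ccccc3)c12 | intermediate
6 | 5,7-bis(benzyloxy)-2,3-epoxy-8-methoxychroman-4-one (cis-fused, racemic; one enantiomer drawn) | O=C1[C@H]2O[C@H]2Oc2c(OC)c(OCc3ccccc3)cc(OCc3ccccc3)c12 | intermediate (not isolated)
7 | 5,7-bis(benzyloxy)-3-hydroxy-8-methoxy-4H-chromen-4-one | O=c1c(O)coc2c(OC)c(OCc3ccccc3)cc(OCc3ccccc3)c12 | intermediate
8 | 2,3-dimethoxyphenol | COc1cccc(O)c1OC | starting material
9 | 5,6,6-trimethoxycyclohexa-2,4-dien-1-one | O=C1C=CC=C(OC)C1(OC)OC | intermediate (not isolated)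
10 | 5,7-bis(benzyloxy)-3-hydroxy-8-methoxy-2-(3,4,4-trimethoxy-5-oxocyclohex-2-en-1-yl)-4H-chromen-4-one (racemic) | COC1=CC(CC(=O)C1(OC)OC)c1oc2c(OC)c(OCc3ccccc3)cc(OCc3ccccc3)c2c(=O)c1O | intermediate (not isolated)
11 | 5,7-bis(benzyloxy)-3-hydroxy-2-(3-hydroxy-4,5-dimethoxyphenyl)-8-methoxy-4H-chromen-4-one | COc1cc(-c2oc3c(OC)c(OCc4ccccc4)cc(OCc4ccccc4)c3c(=O)c2O)cc(O)c1OC | intermediate
12 | 3,5,7-trihydroxy-2-(3-hydroxy-4,5-dimethoxyphenyl)-8-methoxy-4H-chromen-4-one | COc1cc(-c2oc3c(OC)c(O)cc(O)c3c(=O)c2O)cc(O)c1OC | target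

**Step count and risks**
Total steps: 6. Longest linear sequence: 6 steps (1 → 12); 8 enters at step 5.

Steps most likely to fail:

1. Step 5 (Proposed new method). The monoketal may dimerize by Diels–Alder reaction before it is intercepted, the oxido-pyranone may add at the methoxy-bearing δ-carbon or through oxygen, or methanol loss may stall. Fallback with known cross-coupling chemistry, setting out from 8 and 7 and coming back at 12:
   - 8 is silylated (TBSCl, imidazole, DMF) to tert-butyl(2,3-dimethoxyphenoxy)dimethylsilane F1.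
   - Sterically controlled Ir-catalysed C–H borylation ([Ir(OMe)(cod)]2, dtbpy, B2pin2, THF, 80 °C) should functionalize the only C–H flanked by two hydrogens and give tert-butyl[2,3-dimethoxy-5-(4,4,5,5-tetramethyl-1,3,2-dioxaborolan-2-yl)phenoxy]dimethylsilane F2.
   - 7 is benzylated (BnBr, K2CO3, DMF) to 3,5,7-tris(benzyloxy)-8-methoxy-4H-chromen-4-one F3.
   - Directed zincation at C2 (TMPZnCl·LiCl, THF, 25 °C) gives [3,5,7-tris(benzyloxy)-8-methoxy-4-oxo-4H-chromen-2-yl]zinc chloride F4 (not isolated), and iodine converts it into 3,5,7-tris(benzyloxy)-2-iodo-8-methoxy-4H-chromen-4-one F5.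
   - Suzuki–Miyaura coupling of F5 with F2 (Pd(dppf)Cl2, CsF, dioxane, 80 °C) gives 3,5,7-tris(benzyloxy)-2-[3-(tert-butyldimethylsilyloxy)-4,5-dimethoxyphenyl]-8-methoxy-4H-chromen-4-one F6.
   - TBAF (THF, 0 °C) gives 3,5,7-tris(benzyloxy)-2-(3-hydroxy-4,5-dimethoxyphenyl)-8-methoxy-4H-chromen-4-one F7, and hydrogenolysis (H2, Pd/C, EtOAc/MeOH) gives 12.

2. Step 2. Protodeiodination or slow C–O bond formation at the doubly ortho-flanked carbon, or base-induced condensation of the ketone, may compete. Fallback without a cross-coupling, setting out from 1 and coming back at 3: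
   - Magnesium-mediated ortho-formylation of the phenol (MgCl2, Et3N, paraformaldehyde, MeCN, reflux) at the only free ortho position gives 3-acetyl-4,6-bis(benzyloxy)-2-hydroxybenzaldehyde F8.
   - Dakin oxidation (30% H2O2, aq. NaOH, THF, 0 °C) passes through 3-acetyl-4,6-bis(benzyloxy)-2-hydroxyphenyl formate F9 (not isolated) and gives 1-[4,6-bis(benzyloxy)-2,3-dihydroxyphenyl]ethan-1-one F10.
   - Methylation of the dianion (NaH 2.1 equiv, DMF, 0 °C; MeI 1.0 equiv) should occur at the phenoxide that is not conjugated with the ketone and give 3.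

3. Step 4. Hydroxide or hydroperoxide may open the 2-unsubstituted pyranone at C2 (retro-Claisen loss of the formyl carbon) faster than the epoxide forms. Fallback that brings in the C3 oxygen at the chromanone level, setting out from 5 and coming back at 7:
   - Conjugate reduction (L-Selectride, THF, −78 °C) gives 5,7-bis(benzyloxy)-8-methoxychroman-4-one F11.
   - α-Nitrosation (isoamyl nitrite, conc. HCl, EtOH/THF, 0 °C → rt) gives 5,7-bis(benzyloxy)-3-(hydroxyimino)-8-methoxychroman-4-one F12, which is hydrolysed in the aqueous acid to the chroman-3,4-dione, that is, its enol 7.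

**Further compounds**
F1 | step 5 | tert-butyl(2,3-dimethoxyphenoxy)dimethylsilane | COc1cccc(O[Si](C)(C)C(C)(C)C)c1OC
F2 | step 5 | tert-butyl[2,3-dimethoxy-5-(4,4,5,5-tetramethyl-1,3,2-dioxaborolan-2-yl)phenoxy]dimethylsilane | COc1cc(B2OC(C)(C)C(C)(C)O2)cc(O[Si](C)(C)C(C)(C)C)c1OC
F3 | step 5 | 3,5,7-tris(benzyloxy)-8-methoxy-4H-chromen-4-one | O=c1c(OCc2ccccc2)coc2c(OC)c(OCc3ccccc3)cc(OCc3ccccc3)c12
F4 | step 5 | [3,5,7-tris(benzyloxy)-8-methoxy-4-oxo-4H-chromen-2-yl]zinc chloride | O=c1c(OCc2ccccc2)c([Zn]Cl)oc2c(OC)c(OCc3ccccc3)cc(OCc3ccccc3)c12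
F5 | step 5 | 3,5,7-tris(benzyloxy)-2-iodo-8-methoxy-4H-chromen-4-one | O=c1c(OCc2ccccc2)c(I)oc2c(OC)c(OCc3ccccc3)cc(OCc3ccccc3)c12
F6 | step 5 | 3,5,7-tris(benzyloxy)-2-[3-(tert-butyldimethylsilyloxy)-4,5-dimethoxyphenyl]-8-methoxy-4H-chromen-4-one | COc1cc(-c2oc3c(OC)c(OCc4ccccc4)cc(OCc4ccccc4)c3c(=O)c2OCc2ccccc2)cc(O[Si](C)(C)C(C)(C)C)c1OC
F7 | step 5 | 3,5,7-tris(benzyloxy)-2-(3-hydroxy-4,5-dimethoxyphenyl)-8-methoxy-4H-chromen-4-one | COc1cc(-c2oc3c(OC)c(OCc4ccccc4)cc(OCc4ccccc4)c3c(=O)c2OCc2ccccc2)cc(O)c1OC
F8 | step 2 | 3-acetyl-4,6-bis(benzyloxy)-2-hydroxybenzaldehyde | CC(=O)c1c(O)c(C=O)c(OCc2ccccc2)cc1OCc1ccccc1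
F9 | step 2 | 3-acetyl-4,6-bis(benzyloxy)-2-hydroxyphenyl formate | CC(=O)c1c(O)c(OC=O)c(OCc2ccccc2)cc1OCc1ccccc1
F10 | step 2 | 1-[4,6-bis(benzyloxy)-2,3-dihydroxyphenyl]ethan-1-one | CC(=O)c1c(O)c(O)c(OCc2ccccc2)cc1OCc1ccccc1
F11 | step 4 | 5,7-bis(benzyloxy)-8-methoxychroman-4-one | O=C1CCOc2c(OC)c(OCc3ccccc3)cc(OCc3ccccc3)c12
F12 | step 4 | 5,7-bis(benzyloxy)-3-(hydroxyimino)-8-methoxychroman-4-one (oxime geometry not defined) | O=C1C(=NO)COc2c(OC)c(OCc3ccccc3)cc(OCc3ccccc3)c12
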